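(The readings come from a simulation from invented constants, noise included.)

The ratio of coupling partner to starting material is 1.05 in Tuesday's, Thursday's and the new flask, yet Thursday's run stands still with 19.6 % starting material left.

all flasks: starting material 10 mM (in portions, 4); coupling partner 10.5 mM

| flask | free catalyst | remark | time |
|---|---|---|---|
| Tuesday's | 25 µM | run made earlier; portions every 30 s |  |
| Thursday's | 100 µM | run made earlier; portions every 30 s |  |
| flask | 50 µM | the portions of starting material follow each other after 30 s, the first at the start | 40 min |

| run | time / min | starting material / % | target / % |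
|---|---|---|---|
| Tuesday's | 2.00 | 73.2 | 23.6 |
| Tuesday's | 6.00 | 43.4 | 43.0 |
| Tuesday's | 12.0 | 29.0 | 51.3 |
| Tuesday's | 20.0 | 22.6 | 55.2 |
| Tuesday's | 25.0 | 21.2 | 56.1 |
| Tuesday's | 30.0 | 20.3 | 55.9 |
| Thursday's | 2.50 | 36.3 | 47.9 |
| Thursday's | 4.00 | 26.3 | 52.4 |
| Thursday's | 8.00 | 20.4 | 56.2 |
| Thursday's | 12.0 | 19.7 | 56.0 |
| Thursday's | 20.0 | 19.6 | 56.7 |
| Thursday's | 30.0 | 19.6 | 56.4 |

(each reading ± 0.3 percentage points)

- the numbers in the tables scatter by 0.3 percentage points (one standard deviation)

1. part of the starting material gone at 40 min
2. the target standing at 40 min, as a percentage of the starting material charged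

Thursday's run has 80.4 % of the starting material gone and 56.4 % target, so something besides target forms. Our guess is that target is lost in proportion to what stands. Let x be the fraction of starting material gone and y the target as a fraction of that charge, with dy/dx = 1 − κy, so y = (1 − e^(−κx))/κ. Here κ, a selectivity factor, is the target lost per unit of starting material consumed and per unit of target standing. Trial values 0.7 and 1 bracket Thursday's plateau, and interpolating gives κ = 0.945.

Is that merely a curve through one point? On Tuesday's reading at 2.00 min it gives 23.7 % against 23.6 %, but at 6.00 min it gives 43.8 % against 43.0 %, so we trust it to about a point.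

Why stop there? If each target costs one partner and each other product two, the use is 2x − y = 104 % of the starting-material charge against 105 % charged, so we take the partner as the limiting reagent. Is 40 min long enough? Scaling time by catalyst, the flask reaches 20.0 min of Thursday's time, longer than the 12.0 min at which Thursday's run had levelled. The scaling is rough, but close to the plateau the runs agree: Tuesday's 30.0 min equals 7.50 min of Thursday's and reads 20.3 %, against 20.4 % at 8.00 min. We expect about 80.4 % gone and 56.4 % target.

The forecast says 80.4 % gone and 56.4 % target, taking the flask's time as about 20 min of Thursday's run, “which is fully at plateau”.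

The flask gives 80.6 % gone and 56.3 % target; κ at that conversion gives 56.4 %.

    starting material + catalyst intermediate A ⇌ catalyst intermediate B (K = 180 L mol⁻¹, k = 1200 L mol⁻¹ s⁻¹)
    catalyst intermediate C ⇌ free catalyst + target (K = 0.00400 M, k = 9.70 s⁻¹)
    coupling partner + free catalyst → catalyst intermediate A (k = 370 L mol⁻¹ s⁻¹)
    catalyst intermediate B ⇌ by-product + catalyst intermediate C (K = 0.00880 M, k = 6.80 s⁻¹)
    coupling partner + free catalyst + target → free catalyst + over-reaction product (k = 35000 L² mol⁻² s⁻¹)

At 1.50 min, with 64.3 % of its charge of coupling partner present, the flask held 28.0 % target and 4.54 % over-reaction product. By 20.0 min the partner was down to 0.474 % of its charge, with 24.0 % over-reaction product, and target stood at 56.1 % then and 56.3 % at 40.0 min.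

In the neighbour charged with 26 mM of coupling partner, 2.60 equiv, κ at x = 1 gives 64.7 % target and a partner use of 1.35 equivalents, less than that charge. The simulation gives 100 % gone and 64.6 % target.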